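All runs were generated by integration on assumed constants; scatter was added.

A racemate under a single-handed catalyst tempts one to reckon a resolution, with the product excess sinking towards zero as conversion ends. The delta run refuses that picture: its left-handed product reaches 64.3% at 5.00 h, more than the half of the charge that entered as left-handed substrate. Right-handed substrate must therefore have turned into left-handed substrate.

| flask | left-handed substrate | right-handed substrate | reagent | free catalyst | precatalyst | added ligand | remark | time |
|---|---|---|---|---|---|---|---|---|
| gamma | 0.10 M | 0.10 M | 1.5 equiv (fed, over 1.0 h) | 1 mol% | 0.1 mol% | 4.2 mM | run made earlier |  |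
| delta | 0.10 M | 0.10 M | 6 equiv (fed, over 1.0 h) | 1 mol% | 0.1 mol% | 4.2 mM | run made earlier |  |
| flask | 0.10 M | 0.10 M | 3.00 equiv (fed, over 1.0 h) | 1 mol% | 0.1 mol% | 4.2 mM |  | 4.0 h |

| run | time / h | left-handed product / % | right-handed product / % |
|---|---|---|---|
| gamma | 0.417 | 9.3 | 5.2 |
| gamma | 0.833 | 24.0 | 13.1 |
| gamma | 2.00 | 39.2 | 20.5 |
| gamma | 5.00 | 40.3 | 21.9 |
| delta | 0.417 | 29.2 | 16.3 |
| delta | 0.833 | 52.8 | 28.9 |
| delta | 2.00 | 62.2 | 34.6 |
| delta | 5.00 | 64.3 | 35.1 |

(readings scatter by 0.5 percentage points)

- left-handed product and right-handed product together, in percent of the left-handed substrate and right-handed substrate charged together, at 4.0 h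
- excess of left-handed product over right-handed product in the product at 4.0 h
- whether the exchange between left-handed substrate and right-handed substrate keeps pace with the reaction: how far the product's excess at 4.0 h gets from its value without exchange to its value with instant exchange (above 80% keeps pace, below 20% hardly takes part, else lags behind)

- free catalyst is single-handed; left-handed substrate and right-handed substrate are mirror images of each other, charged as a racemate, each of them at the stated concentration
- an excess is below zero if the other one leads

The plateau readings give 1.84 in the gamma run and 1.83 in the delta run, so these readings show no dependence on the dose beyond their scatter of 0.5 percentage points. Pooled, they give 1.84: the product ratio, left-handed over right-handed product, read as a selectivity factor. With exchange abreast of the reaction, this ratio as read means an excess of 29.5%.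

The flask is fed at half of the delta rate with the same catalyst charges, so my own reckoning is that the exchange keeps pace. Its yield should lie between the plateaus of 62.2% and 99.4%.

The forecast gave 87%, 29.2% and keeps pace, holding that “racemisation easily keeps pace”.

The flask gives 89.9% and 29.9%, which is 0.4 points from the excess of the ratio. The exchange keeps pace, at 93% of the way from no exchange to instant exchange.

    left-handed substrate + racemization catalyst ⇌ right-handed substrate + racemization catalyst, rate k1*[racemization catalyst]*[left-handed substrate] forward; the back reaction follows from the equilibrium constant (k = 3600 /M/min)
    2 reagent → homo dimer (k = 0.180 /M/min)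
    racemization catalyst + added ligand ⇌ idle complex, settled at all times (K = 110 /M)
    reagent + free catalyst + right-handed substrate → free catalyst + right-handed product (k = 240 /M²/min)
    precatalyst → racemization catalyst (k = 0.0360 /min)
    reagent + free catalyst + left-handed substrate → free catalyst + left-handed product (k = 460 /M²/min)

At 4.00 h in the flask, the exchange evens the substrates with a half-time of 1.40 min, far shorter than the 5.8 h half-life of left-handed substrate by coupling. At the end of the feed, left-handed and right-handed substrate already stand at 15.1% and 15.7%.

In the neighbour flask with 4 mol% of free catalyst, where the yield is >99.9%, the ratio puts right-handed product at 35.2% of the charge. The computed flask holds 36.2%, with an excess of 27.5%.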